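**Plan**

1. Numbering follows the isochromene core (C1, O2, C3, C4, C4a, C5–C8, C8a; ring A = carbocycle, ring B = pyran). The retrosynthesis cuts ring A at C4a=C5 and at C8–C8a, then the acrylate C=C, the ester C–O bond and the C2–C3 bond of the hexanol.
2. Enabling feature: ring B is a 4-ylidene-4H-pyran, so C4a is the carbonyl carbon and C8a the α-carbon of a γ-pyrone. Kojic acid carries exactly this pair as C=O and enol OH (→ OTf), a 1,2-dielectrophile for the C8 (ester α-carbon) and C5 (methyl ketone) ends of a citramalate chain.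
3. Forward: ring B is bought as kojic acid and dressed (5-O-triflate, CH2OH → CHO → E-acrylate). The C5–C8 chain comes from (R)-citramalic acid, whose α-hydroxy acid is tied into a temporary dioxolanone ring and methylenated to a 5-methylidene-1,3-dioxolane; this masks the C7 hydroxyl and C6 ketone and leaves C8 as the only enolisable carbon.
4. Ring A is closed last, in one pot: palladium coupling of the C8 silyl ketene acetal with the pyranonyl triflate (C8–C8a), then acid unmasking and cyclodehydration onto the pyrone carbonyl (C4a=C5). The helper ring and the tert-butyl ester fall in the same acid.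
5. Stereochemistry: C7 (R) from (R)-citramalic acid; C8 (R) by base equilibration to the epimer with the ester cis to the C7 hydroxyl; hexanol C4 (S) from (S)-1-bromo-2-methylbutane and C2 (S) by lipase resolution; E-alkene from a stabilised Wittig reagent.

Key step: step 10

Assumption: the 8R epimer (ester cis to the C7 hydroxyl, anti to the C7 methyl) is taken to be the thermodynamically preferred C8 epimer, as expected from allylic strain with C1–H and the C7–OH···O=C6 hydrogen bond.

**Route**

Step 1
Reactants: 1 (S)-1-bromo-2-methylbutane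
Product: 3 (4S)-4-methylhexan-2-ol as a mixture of C2 epimers, via Grignard reagent 2 (not isolated)
Conditions: Mg turnings, THF, reflux; then acetaldehyde, −78 °C → 0 °C; aq. NH4Cl
Reagents that add atoms: acetaldehyde, CC=O
Why: Grignard formation and addition to an aldehyde; the C4 stereocentre is β to the carbon–magnesium bond and is untouched, and the new carbinol centre forms without control and is sorted in step 2.

Step 2
Reactants: 3 (4S)-4-methylhexan-2-ol (C2 epimers)
Product: 4 (2S,4S)-4-methylhexan-2-ol
Conditions: immobilised Candida antarctica lipase B, vinyl acetate, hexane, 30 °C, stopped near half conversion; chromatography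
Reagents that add atoms: none
Why: Lipase-catalysed kinetic resolution by transesterification: for methyl carbinols the enzyme acylates the 2R epimer, so the 2S,4S alcohol should remain unreacted and separate from the 2R,4S acetate by chromatography.

Step 3
Reactants: 5 (R)-citramalic acid
Product: 6 2-[(4R)-2,2,4-trimethyl-5-oxo-1,3-dioxolan-4-yl]acetic acid
Conditions: 2,2-dimethoxypropane, TsOH·H2O (cat.), CH2Cl2, rt
Reagents that add atoms: 2,2-dimethoxypropane, COC(C)(C)OC
Why: Acid-catalysed acetonide formation of an α-hydroxy acid: the five-membered dioxolanone should form in preference to the six-membered alternative and leaves the CH2CO2H arm free, with the quaternary stereocentre not involved.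

Step 4
Reactants: 6 2-[(4R)-2,2,4-trimethyl-5-oxo-1,3-dioxolan-4-yl]acetic acid; 4 (2S,4S)-4-methylhexan-2-ol
Product: 7 (2S,4S)-4-methylhexan-2-yl 2-[(4R)-2,2,4-trimethyl-5-oxo-1,3-dioxolan-4-yl]acetate
Conditions: DCC, DMAP (cat.), CH2Cl2, 0 °C → rt
Reagents that add atoms: none
Why: Steglich esterification; the bond is made at the acyl carbon, so the carbinol configuration of 4 is retained, and the dioxolanone is inert to DMAP catalysis.

Step 5
Reactants: 7 (2S,4S)-4-methylhexan-2-yl 2-[(4R)-2,2,4-trimethyl-5-oxo-1,3-dioxolan-4-yl]acetate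
Product: 8 (2S,4S)-4-methylhexan-2-yl 2-[(4R)-2,2,4-trimethyl-5-methylidene-1,3-dioxolan-4-yl]acetate
Conditions: Cp2TiMe2 (1.3 equiv), toluene, 65 °C, dark; filtration through basic alumina
Reagents that add atoms: dimethyltitanocene Cp2TiMe2, [CH3-].[CH3-].[Ti+4].c1cc[cH-]c1.c1cc[cH-]c1
Why: Petasis methylenation of a lactone carbonyl: the strained, acylal-type dioxolanone carbonyl is the more electrophilic of the two esters and should react first, giving an enol-ether acetal that masks the C7 hydroxyl and the C6 ketone and carries the future C5 as =CH2, so that C8 is the only enolisable carbon left.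

Step 6
Reactants: 8 (2S,4S)-4-methylhexan-2-yl 2-[(4R)-2,2,4-trimethyl-5-methylidene-1,3-dioxolan-4-yl]acetate
Product: 9 trimethylsilyl ketene acetal of 8, trimethyl{[1-{[(2S,4S)-4-methylhexan-2-yl]oxy}-2-[(4R)-2,2,4-trimethyl-5-methylidene-1,3-dioxolan-4-yl]ethenyl]oxy}silane (E/Z mixture)
Conditions: LiN(iPr)2, TMSCl present from the start, THF, −78 °C; pentane, filtration, used crude
Reagents that add atoms: chlorotrimethylsilane, C[Si](C)(C)Cl
Why: Kinetic ester enolisation with internal silyl quench (O-silylation to the ketene acetal): trapping at −78 °C as the enolate forms should outrun β-elimination of the acetal oxygen at C7.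

Step 7
Reactants: 10 kojic acid (5-hydroxy-2-(hydroxymethyl)-4H-pyran-4-one)
Product: 11 6-(hydroxymethyl)-4-oxo-4H-pyran-3-yl trifluoromethanesulfonate
Conditions: PhNTf2, Et3N, MeCN, 0 °C → rt
Reagents that add atoms: N-phenylbis(trifluoromethanesulfonimide), O=S(=O)(N(c1ccccc1)S(=O)(=O)C(F)(F)F)C(F)(F)F
Why: Chemoselective O-sulfonylation: only the acidic enolic hydroxyl is deprotonated by Et3N and reacts with the mild triflimide, while the primary alcohol stays free.

Step 8
Reactants: 11 6-(hydroxymethyl)-4-oxo-4H-pyran-3-yl trifluoromethanesulfonate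
Product: 12 6-formyl-4-oxo-4H-pyran-3-yl trifluoromethanesulfonate
Conditions: Dess–Martin periodinane, CH2Cl2, rt
Reagents that add atoms: none
Why: Dess–Martin oxidation of a primary alcohol to the aldehyde under neutral conditions that the enol triflate should tolerate.

Step 9
Reactants: 12 6-formyl-4-oxo-4H-pyran-3-yl trifluoromethanesulfonate
Product: 13 tert-butyl (2E)-3-{4-oxo-5-[(trifluoromethanesulfonyl)oxy]-4H-pyran-2-yl}prop-2-enoate
Conditions: Ph3P=CHCO2tBu, CH2Cl2, rt
Reagents that add atoms: tert-butyl (triphenylphosphoranylidene)acetate, CC(C)(C)OC(=O)C=P(c1ccccc1)(c1ccccc1)c1ccccc1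
Why: Wittig olefination with a stabilised ylide, which should give the E-acrylate and needs no added base.

Step 10
Reactants: 13 tert-butyl (2E)-3-{4-oxo-5-[(trifluoromethanesulfonyl)oxy]-4H-pyran-2-yl}prop-2-enoate; 9 trimethylsilyl ketene acetal of 8
Product: 16 (2E)-3-[(7R)-7-hydroxy-7-methyl-8-({[(2S,4S)-4-methylhexan-2-yl]oxy}carbonyl)-6-oxo-7,8-dihydro-6H-isochromen-3-yl]prop-2-enoic acid as a mixture of C8 epimers, via coupled ester 14 (not isolated), via hydroxy ketone 15 (not isolated)
Conditions: Pd2(dba)3 (2.5 mol%), XPhos (6 mol%), LiOAc (2 equiv), THF, 65 °C; then evaporation, TFA/H2O (9:1), 0 °C → 40 °C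
Reagents that add atoms: water, O
Why: Proposed new method: zerovalent palladium inserts into the C8a–OTf bond of 13, acetate-assisted transmetalation of 9 (whose only enolisable carbon is C8, the ketone being locked in the methylidene-dioxolane, and whose C7 carries no hydrogen for β-hydride loss) and reductive elimination forge C8–C8a, the closest known type being the palladium-catalysed coupling of aryl and vinyl triflates with ester silyl ketene acetals. Aqueous TFA then hydrolyses the enol-ether acetal of 14 to the C5 methyl ketone and C7 carbinol of 15, protonates the γ-pyrone to a 4-hydroxypyrylium ion, and the ketone enol adds to C4a and loses water to give the 4-ylidene-4H-pyran (C4a=C5), the closest known type being the Knoevenagel-type condensation of 4-pyranones through 4-oxypyrylium ions, which is established for C–H acids but not for a simple ketone enol. Ring A closes by a 6-exo-trig aldol addition (C5 onto the exocyclic C4a=OH+ bond) followed by dehydration. C7 is a spectator and keeps the R configuration of citramalic acid, whereas C8 is created without control in the coupling and is corrected in step 11. The selectivity needed is attack at C4a and not at C1: addition at C1 gives a non-aromatic 2H-pyran that can revert, while addition at C4a becomes irreversible through loss of water to an aromatic pyrylium ion, so the strongly acidic, equilibrating medium should funnel the material to 16. The same acid cleaves the tert-butyl ester.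

Step 11
Reactants: 16 bicyclic acid as a mixture of C8 epimers
Product: 17 (2E)-3-[(7R,8R)-7-hydroxy-7-methyl-8-({[(2S,4S)-4-methylhexan-2-yl]oxy}carbonyl)-6-oxo-7,8-dihydro-6H-isochromen-3-yl]prop-2-enoic acid (target)
Conditions: DBU (2.2 equiv), CH2Cl2, 0 °C → rt; aq. NaH2PO4; preparative HPLC
Reagents that add atoms: none
Why: Base-mediated epimerisation of C8–H (α to the ester and allylic to the C1=C8a enol ether) through its dienolate should place the material under thermodynamic control, where the 8R epimer is expected to be favoured because the ester sits pseudo-axial away from C1–H and anti to the C7 methyl while the pseudo-equatorial C7–OH keeps its hydrogen bond to the C6 carbonyl; C7 has no enolisable hydrogen, and the tertiary alcohol stays protonated with an amidine base, which guards against retro-aldol cleavage.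

**Compound list**

1 | (S)-1-bromo-2-methylbutane | CC[C@H](C)CBr | starting material
2 | [(2S)-2-methylbutyl]magnesium bromide | CC[C@H](C)C[Mg]Br | intermediate
3 | (4S)-4-methylhexan-2-ol, both C2 epimers | CC[C@H](C)CC(C)O | intermediate
4 | (2S,4S)-4-methylhexan-2-ol | CC[C@H](C)C[C@H](C)O | intermediate
5 | (R)-citramalic acid, (2R)-2-hydroxy-2-methylbutanedioic acid | C[C@@](O)(CC(=O)O)C(=O)O | starting material
6 | 2-[(4R)-2,2,4-trimethyl-5-oxo-1,3-dioxolan-4-yl]acetic acid | C[C@]1(CC(=O)O)OC(C)(C)OC1=O | intermediate
7 | (2S,4S)-4-methylhexan-2-yl 2-[(4R)-2,2,4-trimethyl-5-oxo-1,3-dioxolan-4-yl]acetate | CC[C@H](C)C[C@H](C)OC(=O)C[C@@]1(C)OC(C)(C)OC1=O | intermediate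
8 | (2S,4S)-4-methylhexan-2-yl 2-[(4R)-2,2,4-trimethyl-5-methylidene-1,3-dioxolan-4-yl]acetate | CC[C@H](C)C[C@H](C)OC(=O)C[C@@]1(C)OC(C)(C)OC1=C | intermediate
9 | trimethylsilyl ketene acetal of 8 (E/Z mixture) | CC[C@H](C)C[C@H](C)OC(O[Si](C)(C)C)=C[C@@]1(C)OC(C)(C)OC1=C | intermediate
10 | kojic acid, 5-hydroxy-2-(hydroxymethyl)-4H-pyran-4-one | OCC1=CC(=O)C(O)=CO1 | starting material
11 | 6-(hydroxymethyl)-4-oxo-4H-pyran-3-yl trifluoromethanesulfonate | OCC1=CC(=O)C(OS(=O)(=O)C(F)(F)F)=CO1 | intermediate
12 | 6-formyl-4-oxo-4H-pyran-3-yl trifluoromethanesulfonate | O=CC1=CC(=O)C(OS(=O)(=O)C(F)(F)F)=CO1 | intermediate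
13 | tert-butyl (2E)-3-{4-oxo-5-[(trifluoromethanesulfonyl)oxy]-4H-pyran-2-yl}prop-2-enoate | CC(C)(C)OC(=O)/C=C/C1=CC(=O)C(OS(=O)(=O)C(F)(F)F)=CO1 | intermediate
14 | tert-butyl (2E)-3-{5-[2-{[(2S,4S)-4-methylhexan-2-yl]oxy}-2-oxo-1-[(4R)-2,2,4-trimethyl-5-methylidene-1,3-dioxolan-4-yl]ethyl]-4-oxo-4H-pyran-2-yl}prop-2-enoate, both C8 epimers | CC[C@H](C)C[C@H](C)OC(=O)C([C@@]1(C)OC(C)(C)OC1=C)C1=COC(/C=C/C(=O)OC(C)(C)C)=CC1=O | intermediate
15 | tert-butyl (2E)-3-{5-[(2R)-2-hydroxy-2-methyl-1-({[(2S,4S)-4-methylhexan-2-yl]oxy}carbonyl)-3-oxobutyl]-4-oxo-4H-pyran-2-yl}prop-2-enoate, both C8 epimers | CC[C@H](C)C[C@H](C)OC(=O)C([C@@](C)(O)C(C)=O)C1=COC(/C=C/C(=O)OC(C)(C)C)=CC1=O | intermediate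
16 | (2E)-3-[(7R)-7-hydroxy-7-methyl-8-({[(2S,4S)-4-methylhexan-2-yl]oxy}carbonyl)-6-oxo-7,8-dihydro-6H-isochromen-3-yl]prop-2-enoic acid, both C8 epimers | CC[C@H](C)C[C@H](C)OC(=O)C1C2=COC(/C=C/C(=O)O)=CC2=CC(=O)[C@]1(C)O | intermediate
17 | (2E)-3-[(7R,8R)-7-hydroxy-7-methyl-8-({[(2S,4S)-4-methylhexan-2-yl]oxy}carbonyl)-6-oxo-7,8-dihydro-6H-isochromen-3-yl]prop-2-enoic acid | CC[C@H](C)C[C@H](C)OC(=O)[C@@H]1C2=COC(/C=C/C(=O)O)=CC2=CC(=O)[C@]1(C)O | target

**Count and risks**

Total steps: 11. Longest linear sequence: 7 steps (steps 1, 2, 4, 5, 6, 10, 11; from 1 to 17).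

Steps most likely to fail:

1. Step 10 (carries the new-method label). What may go wrong: transmetalation of the hindered ketene acetal may be too slow, so that the triflate is lost to reduction or hydrolysis. The ring closure may also proceed by conjugate addition at C1 instead of addition to the C4a carbonyl, which opens the pyran ring. Fallback with known reaction types, setting out from 13 and 9 and coming back at 16: the coupling is run alone and coupled ester 14 is isolated. PPTS in wet acetone unmasks it to hydroxy ketone 15. MeOTf (CH2Cl2, 0 °C) O-methylates the pyrone to the 4-methoxypyrylium triflate F1. 2,6-Lutidine then induces ipso-substitution of methoxide at C4a by the ketone enol, the classical route from 4-alkoxypyrylium salts to 4-ylidene-4H-pyrans, in which the leaving group fixes the site of attack; this gives the bicyclic tert-butyl ester F2. TFA/CH2Cl2 cleaves the tert-butyl ester and returns 16.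

2. Step 5. What may go wrong: loss of chemoselectivity, with the side-chain ester methylenated as well, or hydrolysis of the enol-ether acetal during isolation. Fallback setting out from 7 and coming back at 16: the ketone is introduced by acyl substitution instead of a titanium carbene. MeNH(OMe)·HCl/iPrMgCl (THF, −20 °C) opens the activated dioxolanone to the hydroxy Weinreb amide F3. MeMgBr (THF, −78 → 0 °C) gives the hydroxy methyl ketone F4. LiN(iPr)2/TMSCl (3.3 equiv, −78 °C) gives the tris(trimethylsilyl) derivative F5 (C7 TMS ether, terminal TMS enol ether, ester TMS ketene acetal). F5 is coupled with 13 under the palladium/LiOAc conditions of step 10, where acetate should activate only the more labile ketene acetal, to give the coupled bis-silyl ester F6, which is not isolated. The TFA stage cleaves both silyl groups to 15 and closes ring A to 16.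

3. Step 11. What may go wrong: loss of the C7 hydroxyl by E1cB elimination from the C8 enolate (dehydration to the fully conjugated isochromenone), or migration of the C1=C8a double bond by reprotonation of the dienolate at C1. Fallback setting out from 16 and coming back at 17, with no new compound: C8 is epimerised without an enolate, by reversible hydrogen-atom transfer. A hindered thiol (tert-dodecanethiol, catalytic) with AIBN in benzene at 70 °C generates a thiyl radical that abstracts the weak C8–H (α to the ester and allylic), and the thiol returns the hydrogen. The epimers should then equilibrate under neutral conditions in which hydroxide cannot leave.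

**Further compounds**

F1 | step 10 | 2-[(E)-2-(tert-butoxycarbonyl)ethenyl]-5-[(2R)-2-hydroxy-2-methyl-1-({[(2S,4S)-4-methylhexan-2-yl]oxy}carbonyl)-3-oxobutyl]-4-methoxypyrylium trifluoromethanesulfonate (both C8 epimers) | CC[C@H](C)C[C@H](C)OC(=O)C([C@@](C)(O)C(C)=O)c1c[o+]c(/C=C/C(=O)OC(C)(C)C)cc1OC.[O-]S(=O)(=O)C(F)(F)F
F2 | step 10 | tert-butyl (2E)-3-[(7R)-7-hydroxy-7-methyl-8-({[(2S,4S)-4-methylhexan-2-yl]oxy}carbonyl)-6-oxo-7,8-dihydro-6H-isochromen-3-yl]prop-2-enoate (both C8 epimers) | CC[C@H](C)C[C@H](C)OC(=O)C1C2=COC(/C=C/C(=O)OC(C)(C)C)=CC2=CC(=O)[C@]1(C)O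
F3 | step 5 | (2S,4S)-4-methylhexan-2-yl (3R)-3-hydroxy-4-[methoxy(methyl)amino]-3-methyl-4-oxobutanoate | CC[C@H](C)C[C@H](C)OC(=O)C[C@@](C)(O)C(=O)N(C)OC
F4 | step 5 | (2S,4S)-4-methylhexan-2-yl (3R)-3-hydroxy-3-methyl-4-oxopentanoate | CC[C@H](C)C[C@H](C)OC(=O)C[C@@](C)(O)C(C)=O
F5 | step 5 | tris(trimethylsilyl) derivative of F4: C7 TMS ether, C5=C6 TMS enol ether, C8 TMS ketene acetal | CC[C@H](C)C[C@H](C)OC(O[Si](C)(C)C)=C[C@@](C)(O[Si](C)(C)C)C(=C)O[Si](C)(C)C
F6 | step 5 | tert-butyl (2E)-3-{5-[(2R)-2-methyl-1-({[(2S,4S)-4-methylhexan-2-yl]oxy}carbonyl)-2,3-bis(trimethylsilyloxy)but-3-en-1-yl]-4-oxo-4H-pyran-2-yl}prop-2-enoate (both C8 epimers) | CC[C@H](C)C[C@H](C)OC(=O)C([C@@](C)(O[Si](C)(C)C)C(=C)O[Si](C)(C)C)C1=COC(/C=C/C(=O)OC(C)(C)C)=CC1=O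
F0 | step 11 | none | none
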